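## Structural features

- The target is a C30 bis-ether made of two 2,2,5a,7-tetramethyl-decahydro-1-benzoxepine units (an oxepane trans-fused to a cyclohexane along C5a–C9a; 1-benzoxepine numbering is used for the bicycles throughout). The units are joined through their C6 carbons by a CH2–CH2 bridge.
- Each unit has five stereocentres: C3 (secondary oxygen next to the gem-dimethyl ether carbon C2), C5a (quaternary, angular methyl), C6 (CH carrying the bridge), C7 (tertiary acetate) and C9a (CH–O). C9a, C5a, C6 and C7 are contiguous, and C6 sits between two fully substituted carbons.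
- The two units are not the same compound. Unit A has the 3-acetate and is 7R (acetoxy axial, syn to the angular methyl). Unit B has the free 3-hydroxyl and is 7S (acetoxy equatorial). All other centres are alike (3S,5aS,6S,9aS in both).
- There is therefore no C2 axis. A plan that makes one half twice ends in a diastereomer of the target, so each unit needs its own precursor, epimeric at the tertiary carbinol carbon.
- Fragile points are the two tertiary acetates β to C6 (elimination and acyl transfer under base), the tertiary ether bond C2–O1 (ionisation by strong Lewis acids) and the one free hydroxyl that must be told apart from an acetate in an almost identical environment.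
- The real difficulty is the quaternary C5a flanked by C9a–O and C6, the oxepane whose oxygen lies between CMe2 and the ring-fusion carbon, and the need for both C7 epimers.
- The key step exploits two facts. O1–C2(Me2)–C3(O) of each oxepane is the O1–C2–C3 segment of a 2,2-dimethylfuran-3(2H)-one enlarged by two carbons. The C5a–C9a bond joins a quaternary carbon to an oxygen-bearing carbon, which are the internal carbon of a 1,1-disubstituted alkene and C5 of the furanone; a [2+2] makes this bond, and cleaving the old furanone C4–C5 bond then enlarges the five-membered ether to the oxepane.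

## Logic of the disconnections

**40 ⇒ 39.** The C3–H bond of unit B is cut. The only free hydroxyl is carried as a ketone, which cannot be acetylated and needs no protecting group; this is what distinguishes the two units. The gain is one stereocentre and one orthogonal protecting group fewer. The demand is a reagent-controlled hydride transfer as the last step, beside three acetates.

**39 ⇒ 38 ⇒ 37 ⇒ 36.** The two bridge C–H bonds, the three acetyl C–O bonds and then three O–H bonds (to silyl ethers) are cut. Acetates, above all the tertiary ones β to C6, would not survive carbanion chemistry, so they are put on after the halves are joined. The demand is complete acetylation of one secondary and two tertiary hydroxyls, one of them axial, under non-ionising conditions.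

**36 ⇒ 28 + 35.** The central C=C of the two-carbon bridge is cut. It is the only bond that divides the molecule into two C15 pieces of equal complexity, each keeping one bridge carbon. The demand is an olefination between two neopentyl-type carbons in which the carbanion must choose the aldehyde of 35 over its ketone.

**28 ⇒ 27 ⇒ 26 ⇒ 25 ⇒ 24 and 35 ⇒ 34.** Functional-group changes only (O–Si, C3–H, S=O, C–S; aldehyde C–H). Both partners come from the same type of keto alcohol and differ only at C7. The demands are a substitution at a β-branched primary carbon and a reduction whose face is set by the reagent.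

**24 ⇒ 23 ⇒ 22 ⇒ 21 and 34 ⇒ 33 ⇒ 32 ⇒ 31.** The C9a–H bond is removed and the C4–C9a bond is restored, which re-forms the furanone ring inside a cyclobutane. The oxepane is thus never closed at the crowded gem-dimethyl ether carbon; it arises by ring enlargement. The demand is heterolysis of exactly one cyclobutane bond and hydride delivery anti to the angular methyl.

**21 ⇒ 20 and 31 ⇒ 30.** The C5a–C9a and C4–C5 bonds (C1–C7 and C5–C6 of the tricycle) are cut. Two rings and the quaternary carbon disappear and an acyclic furanone–alkene remains. The demand is straight regiochemistry and alkene-face selection by the single allylic stereocentre. Because units A and B differ at C7, two epimeric substrates are needed.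

**20 ⇒ 19 ⇒ 5 + 12 and 30 ⇒ 29 ⇒ 5 + 18.** The bond between the tertiary carbinol carbon and the methine is cut. One C–C bond formation sets both chain stereocentres, and the E or Z geometry of the boron reagent gives the anti or syn pair from one common ketone. The furanone is already present, so no γ-hydroxy ester that could lactonise is ever formed. The demand is enantioface selection on a methyl ketone and geometrically pure boronates.

**5 ⇒ 4 ⇒ 2 + 3 and 2 ⇒ 1.** The furanone C4–C5 bond (Claisen) and the O1–C5 bond (cyclodehydration) are cut. The demand is that the methyl ketone be masked during the condensation.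

**12 ⇒ 11 ⇒ 10 ⇒ 9 ⇒ 8 ⇒ 7 ⇒ 6 and 18 ⇒ 17 ⇒ 16 ⇒ 15 ⇒ 14 ⇒ 13 ⇒ 6.** The CH2–C(alkenyl) bond and the C–I bond are cut. Both boronates come from one alkyne, and the sense of hydrometalation (syn or anti) decides the geometry.

## Other disconnections considered

**Alternative 1:** The cut is the C6–C7 bond of the cyclohexane, with the oxepane already in place.
- Forward step: TiCl4 would activate the methyl ketone of oxepane A2 and the γ-carbon of its allylsilane would attack it (intramolecular Hosomi–Sakurai reaction), giving the bicyclic tertiary alcohol A1 with a vinyl group on C6.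
- In its favour: a thermal, well-understood cyclisation sets C6 and C7 in one step, and the vinyl group is a direct precursor of the bridge carbon. Its mechanism is better precedented than the fragmentation of the chosen plan, and on that point it is the better of the two.
- Against it here: C3, the quaternary C5a and C9a must first be assembled on a flexible monocyclic oxepane, which is the hardest part of the structure and is not addressed by the key step. TiCl4 meets a tertiary ether and an acetate. A1 has the 7R configuration of unit A only, and the closed transition state offers no simple switch to the 7S epimer of unit B.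
- Comparison: the chosen plan creates the quaternary carbon and both rings from an acyclic precursor and reaches both C7 epimers from one ketone. Alternative 1 would be longer because the oxepane and each C7 epimer need their own solution.

**Alternative 2:** The cut is the bond between the angular methyl and C5a, seen as one bond of a cyclopropane.
- Forward step: Et2Zn and CH2I2 (Simmons–Smith reaction) would deliver CH2 to the ring alkene of allylic alcohol A4, syn to the hydroxyl, giving the hydroxy cyclopropane ketal A3. Later removal of the ketal and dissolving-metal opening of the cyclopropane would give the angular methyl and a regiodefined enolate at the future C6.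
- In its favour: hydroxyl direction fixes the quaternary carbon relative to the C9a oxygen very reliably, and each step is classical. The C7 ketone would allow both tertiary carbinol epimers from one intermediate by choosing the order of methyl and oxygen introduction; on that point it is better than the chosen plan, which needs two boron reagents.
- Against it here: the oxepane would be closed last by C–O bond formation at the gem-dimethyl carbon (epoxide opening, seven-membered against six-membered closure), the crowded closure that the chosen plan avoids. The enolate would have to be alkylated at a neopentyl position, and the sequence is long and linear.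
- Comparison: equal or better in stereochemical security at C5a, but worse in step economy and in the way the ether ring is made.

**Alternative 3:** The cut is the C2–C3 bond of the oxepane, seen as the double bond of a cyclic enol ether.
- Forward step: the titanium ethylidene reagent from TiCl4, Zn, PbCl2, CH3CHBr2 and TMEDA (Takai–Utimoto olefination followed by ring closure) would join the acetate carbonyl carbon of olefinic acetate A6 to the internal alkene carbon, giving the 2-methyl-tetrahydrooxepine A5.
- In its favour: the oxepane is closed by C–C and not C–O bond formation, a tactic with solid precedent in fused polyether work; for the ring closure itself it is at least the equal of the fragmentation used here. Silyl and benzyl ethers are tolerated.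
- Against it here: A6 already contains all four cyclohexane stereocentres, so the contiguous array must be built separately. A5 lacks the second methyl at C2 and the C3 oxygen, which need enol ether oxidation and methyl delivery at the acetal carbon, with a new face-selection problem. The reagent is used in large excess and contains lead.
- Comparison: the chosen plan takes the gem-dimethyl group and the C3 oxygen from a commercial hydroxy ketone and forms cyclohexane, quaternary carbon and oxepane in two steps. Alternative 3 would be the more certain ring closure but the longer route.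

Key step: step 11

Assumption: (R)-3,3′-dibromo-1,1′-bi-2-naphthol is taken to send the allyl group to the Re face of ketone 5 (O > CH2 chain > CH3) and its antipode to the Si face; if the sense is the reverse, the two antipodes change places between steps 9 and 17 and nothing else changes.

Assumption: the alkene of step 22 is drawn as E; its geometry is of no consequence because it is hydrogenated in step 25.

## Route

Step 1
Reactants: 1 ethyl levulinate (ethyl 4-oxopentanoate)
Product: 2 ethyl 3-(2-methyl-1,3-dioxolan-2-yl)propanoate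
Conditions: HOCH2CH2OH, p-TsOH·H2O (cat.), toluene, reflux, water separator
Reagents that add atoms: ethane-1,2-diol, OCCO
Why: Acid-catalysed ketalisation with removal of water; the methyl ketone must be masked because the next step uses an excess of amide base and a ketone enolate.

Step 2
Reactants: 2 ethyl 3-(2-methyl-1,3-dioxolan-2-yl)propanoate; 3 3-hydroxy-3-methylbutan-2-one
Product: 5 2,2-dimethyl-5-(3-oxobutyl)furan-3(2H)-one, via β-diketone 4 (not isolated)
Conditions: 3 (2.2 equiv), LiN(iPr)2 (4.5 equiv), THF, −78 → 0 °C; 2, −78 → 20 °C; then 2 M HCl, THF, 20 °C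
Reagents that add atoms: none
Why: Crossed Claisen condensation of the alkoxide–enolate of 3 with ester 2 gives 4; aqueous acid then closes the tertiary hydroxyl onto the distal carbonyl (cyclodehydration to the 3(2H)-furanone) and hydrolyses the ketal, and once the vinylogous ester has formed the 1,4-dicarbonyl relationship that could lead to a furan is gone.

Step 3
Reactants: 6 but-2-yn-1-ol
Product: 7 (but-2-yn-1-yloxy)triethylsilane
Conditions: Et3SiCl, imidazole, CH2Cl2, 0 °C
Reagents that add atoms: chlorotriethylsilane, CC[Si](Cl)(CC)CC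
Why: Standard silylation of a primary alcohol; this triethylsilyl ether stays on the oxygen until step 12, where it can be removed beside the tertiary silyl ether.

Step 4
Reactants: 7 (but-2-yn-1-yloxy)triethylsilane
Product: 9 triethyl{[(2E)-3-iodobut-2-en-1-yl]oxy}silane, via alkenylzirconocene chloride 8 (not isolated)
Conditions: Cp2Zr(H)Cl (2 equiv), THF, 20 → 50 °C; then I2, 0 °C
Reagents that add atoms: iodine, II
Why: Hydrozirconation is a syn addition; with excess hydride and gentle warming the metal settles on the less hindered, methyl-bearing carbon, and iodinolysis with retention gives the E iodide (iodine trans to CH2O).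

Step 5
Reactants: 9 triethyl{[(2E)-3-iodobut-2-en-1-yl]oxy}silane
Product: 12 dipropan-2-yl [(2E)-2-methyl-4-(triethylsilyloxy)but-2-en-1-yl]boronate, via alkenyllithium 10 (not isolated), via borate complex 11 (not isolated)
Conditions: t-BuLi (2 equiv), Et2O, −78 °C; BrCH2B(OiPr)2, −78 → 20 °C; filtered under Ar, used as a toluene solution
Reagents that add atoms: diisopropyl (bromomethyl)boronate, CC(C)OB(CBr)OC(C)C
Why: Iodine–lithium exchange with retention, then Matteson homologation: in the ate complex 11 the alkenyl group migrates from boron to carbon with loss of bromide, so the alkene geometry is carried unchanged into the allylboronate.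

Step 6
Reactants: 6 but-2-yn-1-ol
Product: 14 (2Z)-3-iodobut-2-en-1-ol, via cyclic alkenylaluminate 13 (not isolated)
Conditions: NaAlH2(OCH2CH2OMe)2, THF, 0 → 20 °C; then I2, −78 → 0 °C; aq potassium sodium tartrate
Reagents that add atoms: iodine, II
Why: Alkoxide-directed anti hydroalumination of the propargylic alcohol puts aluminium on the distal carbon, cis to CH2O in a five-membered aluminate; iodinolysis with retention gives the Z iodide.

Step 7
Reactants: 14 (2Z)-3-iodobut-2-en-1-ol
Product: 15 triethyl{[(2Z)-3-iodobut-2-en-1-yl]oxy}silane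
Conditions: Et3SiCl, imidazole, CH2Cl2, 0 °C
Reagents that add atoms: chlorotriethylsilane, CC[Si](Cl)(CC)CC
Why: Standard silylation; the alkenyl iodide is inert.

Step 8
Reactants: 15 triethyl{[(2Z)-3-iodobut-2-en-1-yl]oxy}silane
Product: 18 dipropan-2-yl [(2Z)-2-methyl-4-(triethylsilyloxy)but-2-en-1-yl]boronate, via alkenyllithium 16 (not isolated), via borate complex 17 (not isolated)
Conditions: t-BuLi (2 equiv), Et2O, −78 °C; BrCH2B(OiPr)2, −78 → 20 °C; filtered under Ar, used as a toluene solution
Reagents that add atoms: diisopropyl (bromomethyl)boronate, CC(C)OB(CBr)OC(C)C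
Why: Same exchange and Matteson homologation as in step 5; the Z geometry is retained.

Step 9
Reactants: 5 2,2-dimethyl-5-(3-oxobutyl)furan-3(2H)-one; 12 dipropan-2-yl [(2E)-2-methyl-4-(triethylsilyloxy)but-2-en-1-yl]boronate
Product: 19 5-[(3R,4R)-3-hydroxy-3,5-dimethyl-4-{[(triethylsilyl)oxy]methyl}hex-5-en-1-yl]-2,2-dimethylfuran-3(2H)-one
Conditions: (S)-3,3′-dibromo-1,1′-bi-2-naphthol (15 mol %), PhCF3–toluene 3:1, −35 → 0 °C; aq NaHCO3
Reagents that add atoms: none
Why: Diol-catalysed asymmetric allylboration of a ketone: one isopropoxy group is exchanged for the chiral diol and the allyl group is transferred through a closed chair with the chain of 5 equatorial and its methyl axial; the E boronate places CH2OSiEt3 equatorial and so gives the anti (3R,4R) pair, the catalyst selects the Si face of the ketone, and the furanone carbonyl, a vinylogous ester, does not compete.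

Step 10
Reactants: 19 5-[(3R,4R)-3-hydroxy-3,5-dimethyl-4-{[(triethylsilyl)oxy]methyl}hex-5-en-1-yl]-2,2-dimethylfuran-3(2H)-one
Product: 20 5-[(3R,4R)-3,5-dimethyl-3-[(triethylsilyl)oxy]-4-{[(triethylsilyl)oxy]methyl}hex-5-en-1-yl]-2,2-dimethylfuran-3(2H)-one
Conditions: Et3SiOTf, 2,6-lutidine, CH2Cl2, −78 → 0 °C
Reagents that add atoms: triethylsilyl trifluoromethanesulfonate, CC[Si](CC)(CC)OS(=O)(=O)C(F)(F)F
Why: Silyl triflate and a hindered base silylate the tertiary alcohol; this is done at once because the free γ-hydroxyl could add to C5 of the furanone and form a spiroketal.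

Step 11
Reactants: 20 5-[(3R,4R)-3,5-dimethyl-3-[(triethylsilyl)oxy]-4-{[(triethylsilyl)oxy]methyl}hex-5-en-1-yl]-2,2-dimethylfuran-3(2H)-one
Product: 21 (1R,5R,7S,8R,9R)-3,3,7,9-tetramethyl-9-[(triethylsilyl)oxy]-8-{[(triethylsilyl)oxy]methyl}-2-oxatricyclo[5.4.0.0(1,5)]undecan-4-one
Conditions: hν (λ ≥ 300 nm, Pyrex-filtered Hg lamp), MeCN (0.005 M, Ar-purged), 0 °C
Reagents that add atoms: none
Why: Excitation of the furanone enone and intersystem crossing give a triplet that bonds furanone C5 to the internal alkene carbon through a six-membered, chair-like array (straight mode); the 1,4-diradical so formed (α-keto radical at furanone C4 and the primary CH2 radical) closes the cyclobutane after spin inversion. The closest known reaction type is the intramolecular enone–alkene [2+2] photocycloaddition with a four-atom tether, for which 3(2H)-furanones are competent chromophores. The cyclohexane is closed by 6-exo attack of C5 on the alkene and the cyclobutane by recombination of the diradical; both ring fusions can only be cis. Of the three new stereocentres (C1, C5 and C7 of the tricycle), C1 and C5 follow from C7 through the cis fusions, and C7 is set by the alkene face, which is controlled by the allylic stereocentre C4 of the chain: with CH2OSiEt3 equatorial and the allylic C–H eclipsing the C=CH2 bond (least allylic strain) the methyl ends up cis to CH2OSiEt3. The step needs straight and not crossed regiochemistry, which the four-atom tether secures (six-membered against seven-membered first closure), and it needs this face selectivity, which rests on the allylic stereocentre alone and is an assumption to be verified. C1 and C5 are given up again in step 12, so only the C7/C8 relationship has to be right. The gem-dimethyl group at C2 removes enolisable hydrogens next to the carbonyl and the silyl ethers do not absorb above 300 nm.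

Step 12
Reactants: 21 (1R,5R,7S,8R,9R)-3,3,7,9-tetramethyl-9-[(triethylsilyl)oxy]-8-{[(triethylsilyl)oxy]methyl}-2-oxatricyclo[5.4.0.0(1,5)]undecan-4-one
Product: 24 (5aS,6R,7R,9aS)-6-(hydroxymethyl)-2,2,5a,7-tetramethyl-7-[(triethylsilyl)oxy]octahydro-1-benzoxepin-3(2H)-one, via silyl enol ether 22 (not isolated), via bis-silyl ketone 23 (not isolated)
Conditions: Et3SiH (5 equiv), Me3SiOTf (1.2 equiv), 2,6-di-tert-butyl-4-methylpyridine (0.3 equiv), CH2Cl2, −78 → −40 °C; then Et3N, MeOH; solvent exchange; pyridinium p-toluenesulfonate, MeOH, 0 → 20 °C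
Reagents that add atoms: none
Why: Proposed new method: the photoadduct is a vicinal donor–acceptor cyclobutane (ether oxygen on C1, acyl group on C5), so silylation of the ketone oxygen by Me3SiOTf should break the C1–C5 bond in a retro-aldol sense to a silyl enol ether and an oxocarbenium ion with release of the four-ring strain, and Et3SiH should reduce the cation axially, anti to the angular methyl, to the trans-fused oxepane 22; methanolysis then frees the ketone (23) and, with the pyridinium salt, the primary alcohol, while the tertiary silyl ether stays; the closest known reaction types are the de Mayo retro-aldol opening of enone–alkene photoadducts, the Lewis-acid opening of alkoxy donor–acceptor cyclobutanes and the silane reduction of cyclic oxocarbenium ions.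

Step 13
Reactants: 24 (5aS,6R,7R,9aS)-6-(hydroxymethyl)-2,2,5a,7-tetramethyl-7-[(triethylsilyl)oxy]octahydro-1-benzoxepin-3(2H)-one
Product: 25 (5aS,6S,7R,9aS)-2,2,5a,7-tetramethyl-6-{[(1-phenyl-1H-tetrazol-5-yl)sulfanyl]methyl}-7-[(triethylsilyl)oxy]octahydro-1-benzoxepin-3(2H)-one
Conditions: 1-phenyl-1H-tetrazole-5-thiol, PPh3, diisopropyl azodicarboxylate, THF, 0 → 20 °C
Reagents that add atoms: 1-phenyl-1H-tetrazole-5-thiol, Sc1nnnn1-c1ccccc1
Why: Mitsunobu thioetherification at the primary carbon; the carbon is β-branched between two fully substituted centres, so excess reagents and high concentration are planned, and the ketone and the tertiary silyl ether are inert.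

Step 14
Reactants: 25 (5aS,6S,7R,9aS)-2,2,5a,7-tetramethyl-6-{[(1-phenyl-1H-tetrazol-5-yl)sulfanyl]methyl}-7-[(triethylsilyl)oxy]octahydro-1-benzoxepin-3(2H)-one
Product: 26 (5aS,6S,7R,9aS)-2,2,5a,7-tetramethyl-6-{[(1-phenyl-1H-tetrazol-5-yl)sulfonyl]methyl}-7-[(triethylsilyl)oxy]octahydro-1-benzoxepin-3(2H)-one
Conditions: H2O2 (30 %), (NH4)6Mo7O24·4H2O (cat.), EtOH, 0 → 20 °C
Reagents that add atoms: hydrogen peroxide, OO
Why: Molybdate-catalysed oxidation of the sulfide to the sulfone; the hindered ketone and the tertiary silyl ether are not touched under these nearly neutral conditions.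

Step 15
Reactants: 26 (5aS,6S,7R,9aS)-2,2,5a,7-tetramethyl-6-{[(1-phenyl-1H-tetrazol-5-yl)sulfonyl]methyl}-7-[(triethylsilyl)oxy]octahydro-1-benzoxepin-3(2H)-one
Product: 27 (3S,5aS,6S,7R,9aS)-2,2,5a,7-tetramethyl-6-{[(1-phenyl-1H-tetrazol-5-yl)sulfonyl]methyl}-7-[(triethylsilyl)oxy]decahydro-1-benzoxepin-3-ol
Conditions: (R)-2-methyl-CBS-oxazaborolidine (0.3 equiv), BH3·SMe2, THF, −20 °C; MeOH
Reagents that add atoms: none
Why: Corey–Bakshi–Shibata reduction: the ketone binds to the ring boron anti to its larger, quaternary C2 side and the (R)-catalyst then delivers hydride to the face that gives the (3S)-alcohol; reagent control is chosen because the intrinsic facial bias of the seven-membered ketone is not known.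

Step 16
Reactants: 27 (3S,5aS,6S,7R,9aS)-2,2,5a,7-tetramethyl-6-{[(1-phenyl-1H-tetrazol-5-yl)sulfonyl]methyl}-7-[(triethylsilyl)oxy]decahydro-1-benzoxepin-3-ol
Product: 28 1-phenyl-5-({(3S,5aS,6S,7R,9aS)-2,2,5a,7-tetramethyl-3,7-bis[(triethylsilyl)oxy]decahydro-1-benzoxepin-6-yl}methanesulfonyl)-1H-tetrazole
Conditions: Et3SiOTf, 2,6-lutidine, CH2Cl2, −78 → 0 °C
Reagents that add atoms: triethylsilyl trifluoromethanesulfonate, CC[Si](CC)(CC)OS(=O)(=O)C(F)(F)F
Why: Silylation of the hindered secondary alcohol so that no alkoxide is present in the olefination; all three silyl ethers of the coupled product are then of one kind and leave together in step 23.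

Step 17
Reactants: 5 2,2-dimethyl-5-(3-oxobutyl)furan-3(2H)-one; 18 dipropan-2-yl [(2Z)-2-methyl-4-(triethylsilyloxy)but-2-en-1-yl]boronate
Product: 29 5-[(3S,4R)-3-hydroxy-3,5-dimethyl-4-{[(triethylsilyl)oxy]methyl}hex-5-en-1-yl]-2,2-dimethylfuran-3(2H)-one
Conditions: (R)-3,3′-dibromo-1,1′-bi-2-naphthol (15 mol %), PhCF3–toluene 3:1, −35 → 0 °C; aq NaHCO3
Reagents that add atoms: none
Why: Same diol-catalysed allylboration as in step 9; the Z boronate places CH2OSiEt3 axial in the chair and gives the syn pair, and the antipodal catalyst selects the Re face, so that C4 is the same as in 19 and C3 is inverted.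

Step 18
Reactants: 29 5-[(3S,4R)-3-hydroxy-3,5-dimethyl-4-{[(triethylsilyl)oxy]methyl}hex-5-en-1-yl]-2,2-dimethylfuran-3(2H)-one
Product: 30 5-[(3S,4R)-3,5-dimethyl-3-[(triethylsilyl)oxy]-4-{[(triethylsilyl)oxy]methyl}hex-5-en-1-yl]-2,2-dimethylfuran-3(2H)-one
Conditions: Et3SiOTf, 2,6-lutidine, CH2Cl2, −78 → 0 °C
Reagents that add atoms: triethylsilyl trifluoromethanesulfonate, CC[Si](CC)(CC)OS(=O)(=O)C(F)(F)F
Why: As step 10.

Step 19
Reactants: 30 5-[(3S,4R)-3,5-dimethyl-3-[(triethylsilyl)oxy]-4-{[(triethylsilyl)oxy]methyl}hex-5-en-1-yl]-2,2-dimethylfuran-3(2H)-one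
Product: 31 (1R,5R,7S,8R,9S)-3,3,7,9-tetramethyl-9-[(triethylsilyl)oxy]-8-{[(triethylsilyl)oxy]methyl}-2-oxatricyclo[5.4.0.0(1,5)]undecan-4-one
Conditions: hν (λ ≥ 300 nm, Pyrex-filtered Hg lamp), MeCN (0.005 M, Ar-purged), 0 °C
Reagents that add atoms: none
Why: The same intramolecular enone–alkene [2+2] photocycloaddition as in step 11 on the C9 epimer; the face is again set by the allylic stereocentre with CH2OSiEt3 equatorial, and here the tertiary silyloxy group is equatorial and the C9 methyl axial in the chair.

Step 20
Reactants: 31 (1R,5R,7S,8R,9S)-3,3,7,9-tetramethyl-9-[(triethylsilyl)oxy]-8-{[(triethylsilyl)oxy]methyl}-2-oxatricyclo[5.4.0.0(1,5)]undecan-4-one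
Product: 34 (5aS,6R,7S,9aS)-6-(hydroxymethyl)-2,2,5a,7-tetramethyl-7-[(triethylsilyl)oxy]octahydro-1-benzoxepin-3(2H)-one, via silyl enol ether 32 (not isolated), via bis-silyl ketone 33 (not isolated)
Conditions: Et3SiH (5 equiv), Me3SiOTf (1.2 equiv), 2,6-di-tert-butyl-4-methylpyridine (0.3 equiv), CH2Cl2, −78 → −40 °C; then Et3N, MeOH; solvent exchange; pyridinium p-toluenesulfonate, MeOH, 0 → 20 °C
Reagents that add atoms: none
Why: Proposed new method: as in step 12, Lewis-acid heterolysis of the donor–acceptor cyclobutane bond C1–C5 to silyl enol ether and oxocarbenium ion and axial hydride capture anti to the angular methyl should give the trans-fused oxepane, and methanolysis then frees ketone and primary alcohol; the closest known reaction types are the de Mayo retro-aldol opening, the Lewis-acid opening of alkoxy donor–acceptor cyclobutanes and the silane reduction of cyclic oxocarbenium ions.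

Step 21
Reactants: 34 (5aS,6R,7S,9aS)-6-(hydroxymethyl)-2,2,5a,7-tetramethyl-7-[(triethylsilyl)oxy]octahydro-1-benzoxepin-3(2H)-one
Product: 35 (5aS,6S,7S,9aS)-2,2,5a,7-tetramethyl-3-oxo-7-[(triethylsilyl)oxy]decahydro-1-benzoxepine-6-carbaldehyde
Conditions: 1,1,1-triacetoxy-1,1-dihydro-1,2-benziodoxol-3(1H)-one, NaHCO3, CH2Cl2, 0 → 20 °C
Reagents that add atoms: none
Why: Dess–Martin oxidation under buffered, non-basic conditions, so that the aldehyde is not epimerised at C6 and the β-silyloxy group is not eliminated; in this unit the silyloxy group is equatorial and poorly aligned for elimination, which is why unit B is chosen as the aldehyde partner.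

Step 22
Reactants: 28 1-phenyl-5-({(3S,5aS,6S,7R,9aS)-2,2,5a,7-tetramethyl-3,7-bis[(triethylsilyl)oxy]decahydro-1-benzoxepin-6-yl}methanesulfonyl)-1H-tetrazole; 35 (5aS,6S,7S,9aS)-2,2,5a,7-tetramethyl-3-oxo-7-[(triethylsilyl)oxy]decahydro-1-benzoxepine-6-carbaldehyde
Product: 36 (E)-alkene joining C6 of the bis-silylated unit A to C6 of the keto unit B
Conditions: 28, KN(SiMe3)2, THF, −78 °C; then 35, −78 → 20 °C; aq NH4Cl
Reagents that add atoms: none
Why: Julia–Kocienski olefination: the potassium sulfonyl carbanion adds to the aldehyde, and Smiles rearrangement with loss of SO2 and the tetrazololate gives the alkene; the carbanion is formed first so that 35 never meets free amide base, and the aldehyde is far more electrophilic than the α-quaternary ring ketone.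

Step 23
Reactants: 36 (E)-alkene joining C6 of the bis-silylated unit A to C6 of the keto unit B
Product: 37 alkene triol ketone (3-OH and 7-OH in unit A, 7-OH and 3-oxo in unit B)
Conditions: HF·pyridine, pyridine, THF, 0 → 20 °C
Reagents that add atoms: none
Why: Buffered hydrogen fluoride cleaves the secondary and the two tertiary triethylsilyl ethers; ketone, alkene and ring ethers are inert.

Step 24
Reactants: 37 alkene triol ketone (3-OH and 7-OH in unit A, 7-OH and 3-oxo in unit B)
Product: 38 alkene triacetate ketone
Conditions: Ac2O, Et3N, 4-(dimethylamino)pyridine, CH2Cl2, 20 → 40 °C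
Reagents that add atoms: acetic anhydride, CC(=O)OC(C)=O
Why: Acylpyridinium catalysis acetylates the secondary hydroxyl quickly and the two tertiary ones on warming; the basic medium keeps the tertiary carbinols and the C2–O1 ether from ionising, and the future free hydroxyl is safe as a ketone.

Step 25
Reactants: 38 alkene triacetate ketone
Product: 39 saturated triacetate ketone (3′-oxo precursor of the target)
Conditions: H2 (1 atm), Pd/C (10 %), EtOAc, 20 °C
Reagents that add atoms: none
Why: Heterogeneous hydrogenation of the 1,2-disubstituted alkene; esters and the hindered ketone are not reduced and no allylic C–O bond is present.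

Step 26
Reactants: 39 saturated triacetate ketone (3′-oxo precursor of the target)
Product: 40 target CNP0169816.1
Conditions: (R)-2-methyl-CBS-oxazaborolidine (0.5 equiv), BH3·SMe2, THF, −20 °C; MeOH
Reagents that add atoms: none
Why: Corey–Bakshi–Shibata reduction as in step 15, giving the (3S)-alcohol of unit B under reagent control; acetates are inert to borane at this temperature.

## Compound list

1 | ethyl levulinate | CCOC(=O)CCC(C)=O | starting material
2 | ethyl 3-(2-methyl-1,3-dioxolan-2-yl)propanoate | CCOC(=O)CCC1(C)OCCO1 | intermediate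
3 | 3-hydroxy-3-methylbutan-2-one | CC(=O)C(C)(C)O | starting material
4 | 6-hydroxy-6-methyl-1-(2-methyl-1,3-dioxolan-2-yl)heptane-3,5-dione (not isolated) | CC(C)(O)C(=O)CC(=O)CCC1(C)OCCO1 | intermediate
5 | 2,2-dimethyl-5-(3-oxobutyl)furan-3(2H)-one | CC(=O)CCC1=CC(=O)C(C)(C)O1 | intermediate
6 | but-2-yn-1-ol | CC#CCO | starting material
7 | (but-2-yn-1-yloxy)triethylsilane | CC#CCO[Si](CC)(CC)CC | intermediate
8 | chlorobis(cyclopentadienyl)[(2E)-4-(triethylsilyloxy)but-2-en-2-yl]zirconium (not isolated) | C/C(=C\CO[Si](CC)(CC)CC)[Zr](Cl)(C1C=CC=C1)C1C=CC=C1 | intermediate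
9 | triethyl{[(2E)-3-iodobut-2-en-1-yl]oxy}silane | I/C(C)=C/CO[Si](CC)(CC)CC | intermediate
10 | [(2Z)-4-(triethylsilyloxy)but-2-en-2-yl]lithium (not isolated) | [Li]/C(C)=C/CO[Si](CC)(CC)CC | intermediate
11 | lithium (bromomethyl)di(propan-2-yloxy)[(2Z)-4-(triethylsilyloxy)but-2-en-2-yl]borate (not isolated) | [Li+].CC(C)O[B-](CBr)(OC(C)C)/C(C)=C/CO[Si](CC)(CC)CC | intermediate
12 | dipropan-2-yl [(2E)-2-methyl-4-(triethylsilyloxy)but-2-en-1-yl]boronate | CC(C)OB(C/C(C)=C/CO[Si](CC)(CC)CC)OC(C)C | intermediate
13 | sodium 2,2-bis(2-methoxyethoxy)-3-methyl-2,5-dihydro-1,2-oxaluminol-2-uide (not isolated) | [Na+].COCCO[Al-]1(OCCOC)OCC=C1C | intermediate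
14 | (2Z)-3-iodobut-2-en-1-ol | I/C(C)=C\CO | intermediate
15 | triethyl{[(2Z)-3-iodobut-2-en-1-yl]oxy}silane | I/C(C)=C\CO[Si](CC)(CC)CC | intermediate
16 | [(2E)-4-(triethylsilyloxy)but-2-en-2-yl]lithium (not isolated) | [Li]/C(C)=C\CO[Si](CC)(CC)CC | intermediate
17 | lithium (bromomethyl)di(propan-2-yloxy)[(2E)-4-(triethylsilyloxy)but-2-en-2-yl]borate (not isolated) | [Li+].CC(C)O[B-](CBr)(OC(C)C)/C(C)=C\CO[Si](CC)(CC)CC | intermediate
18 | dipropan-2-yl [(2Z)-2-methyl-4-(triethylsilyloxy)but-2-en-1-yl]boronate | CC(C)OB(C/C(C)=C\CO[Si](CC)(CC)CC)OC(C)C | intermediate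
19 | 5-[(3R,4R)-3-hydroxy-3,5-dimethyl-4-{[(triethylsilyl)oxy]methyl}hex-5-en-1-yl]-2,2-dimethylfuran-3(2H)-one | CC1(C)OC(CC[C@@](C)(O)[C@@H](CO[Si](CC)(CC)CC)C(C)=C)=CC1=O | intermediate
20 | 5-[(3R,4R)-3,5-dimethyl-3-[(triethylsilyl)oxy]-4-{[(triethylsilyl)oxy]methyl}hex-5-en-1-yl]-2,2-dimethylfuran-3(2H)-one | CC1(C)OC(CC[C@@](C)(O[Si](CC)(CC)CC)[C@@H](CO[Si](CC)(CC)CC)C(C)=C)=CC1=O | intermediate
21 | (1R,5R,7S,8R,9R)-3,3,7,9-tetramethyl-9-[(triethylsilyl)oxy]-8-{[(triethylsilyl)oxy]methyl}-2-oxatricyclo[5.4.0.0(1,5)]undecan-4-one | CC1(C)O[C@@]23CC[C@@](C)(O[Si](CC)(CC)CC)[C@@H](CO[Si](CC)(CC)CC)[C@]2(C)C[C@H]3C1=O | intermediate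
22 | (5aS,6R,7R,9aS)-2,2,5a,7-tetramethyl-7-[(triethylsilyl)oxy]-6-{[(triethylsilyl)oxy]methyl}-3-[(trimethylsilyl)oxy]-2,5,5a,6,7,8,9,9a-octahydro-1-benzoxepine (not isolated) | CC[Si](CC)(CC)OC[C@H]2[C@]3(C)CC=C(O[Si](C)(C)C)C(C)(C)O[C@H]3CC[C@@]2(C)O[Si](CC)(CC)CC | intermediate
23 | (5aS,6R,7R,9aS)-2,2,5a,7-tetramethyl-7-[(triethylsilyl)oxy]-6-{[(triethylsilyl)oxy]methyl}octahydro-1-benzoxepin-3(2H)-one (not isolated) | CC[Si](CC)(CC)OC[C@H]2[C@]3(C)CCC(=O)C(C)(C)O[C@H]3CC[C@@]2(C)O[Si](CC)(CC)CC | intermediate
24 | (5aS,6R,7R,9aS)-6-(hydroxymethyl)-2,2,5a,7-tetramethyl-7-[(triethylsilyl)oxy]octahydro-1-benzoxepin-3(2H)-one | OC[C@H]2[C@]3(C)CCC(=O)C(C)(C)O[C@H]3CC[C@@]2(C)O[Si](CC)(CC)CC | intermediate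
25 | (5aS,6S,7R,9aS)-2,2,5a,7-tetramethyl-6-{[(1-phenyl-1H-tetrazol-5-yl)sulfanyl]methyl}-7-[(triethylsilyl)oxy]octahydro-1-benzoxepin-3(2H)-one | c1ccccc1-n1nnnc1SC[C@H]2[C@]3(C)CCC(=O)C(C)(C)O[C@H]3CC[C@@]2(C)O[Si](CC)(CC)CC | intermediate
26 | (5aS,6S,7R,9aS)-2,2,5a,7-tetramethyl-6-{[(1-phenyl-1H-tetrazol-5-yl)sulfonyl]methyl}-7-[(triethylsilyl)oxy]octahydro-1-benzoxepin-3(2H)-one | O=S(=O)(C[C@H]2[C@]3(C)CCC(=O)C(C)(C)O[C@H]3CC[C@@]2(C)O[Si](CC)(CC)CC)c1nnnn1-c1ccccc1 | intermediate
27 | (3S,5aS,6S,7R,9aS)-2,2,5a,7-tetramethyl-6-{[(1-phenyl-1H-tetrazol-5-yl)sulfonyl]methyl}-7-[(triethylsilyl)oxy]decahydro-1-benzoxepin-3-ol | O=S(=O)(C[C@H]2[C@]3(C)CC[C@H](O)C(C)(C)O[C@H]3CC[C@@]2(C)O[Si](CC)(CC)CC)c1nnnn1-c1ccccc1 | intermediate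
28 | 1-phenyl-5-({(3S,5aS,6S,7R,9aS)-2,2,5a,7-tetramethyl-3,7-bis[(triethylsilyl)oxy]decahydro-1-benzoxepin-6-yl}methanesulfonyl)-1H-tetrazole | O=S(=O)(C[C@H]2[C@]3(C)CC[C@H](O[Si](CC)(CC)CC)C(C)(C)O[C@H]3CC[C@@]2(C)O[Si](CC)(CC)CC)c1nnnn1-c1ccccc1 | intermediate
29 | 5-[(3S,4R)-3-hydroxy-3,5-dimethyl-4-{[(triethylsilyl)oxy]methyl}hex-5-en-1-yl]-2,2-dimethylfuran-3(2H)-one | CC1(C)OC(CC[C@](C)(O)[C@@H](CO[Si](CC)(CC)CC)C(C)=C)=CC1=O | intermediate
30 | 5-[(3S,4R)-3,5-dimethyl-3-[(triethylsilyl)oxy]-4-{[(triethylsilyl)oxy]methyl}hex-5-en-1-yl]-2,2-dimethylfuran-3(2H)-one | CC1(C)OC(CC[C@](C)(O[Si](CC)(CC)CC)[C@@H](CO[Si](CC)(CC)CC)C(C)=C)=CC1=O | intermediate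
31 | (1R,5R,7S,8R,9S)-3,3,7,9-tetramethyl-9-[(triethylsilyl)oxy]-8-{[(triethylsilyl)oxy]methyl}-2-oxatricyclo[5.4.0.0(1,5)]undecan-4-one | CC1(C)O[C@@]23CC[C@](C)(O[Si](CC)(CC)CC)[C@@H](CO[Si](CC)(CC)CC)[C@]2(C)C[C@H]3C1=O | intermediate
32 | (5aS,6R,7S,9aS)-2,2,5a,7-tetramethyl-7-[(triethylsilyl)oxy]-6-{[(triethylsilyl)oxy]methyl}-3-[(trimethylsilyl)oxy]-2,5,5a,6,7,8,9,9a-octahydro-1-benzoxepine (not isolated) | CC[Si](CC)(CC)OC[C@H]2[C@]3(C)CC=C(O[Si](C)(C)C)C(C)(C)O[C@H]3CC[C@]2(C)O[Si](CC)(CC)CC | intermediate
33 | (5aS,6R,7S,9aS)-2,2,5a,7-tetramethyl-7-[(triethylsilyl)oxy]-6-{[(triethylsilyl)oxy]methyl}octahydro-1-benzoxepin-3(2H)-one (not isolated) | CC[Si](CC)(CC)OC[C@H]2[C@]3(C)CCC(=O)C(C)(C)O[C@H]3CC[C@]2(C)O[Si](CC)(CC)CC | intermediate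
34 | (5aS,6R,7S,9aS)-6-(hydroxymethyl)-2,2,5a,7-tetramethyl-7-[(triethylsilyl)oxy]octahydro-1-benzoxepin-3(2H)-one | OC[C@H]2[C@]3(C)CCC(=O)C(C)(C)O[C@H]3CC[C@]2(C)O[Si](CC)(CC)CC | intermediate
35 | (5aS,6S,7S,9aS)-2,2,5a,7-tetramethyl-3-oxo-7-[(triethylsilyl)oxy]decahydro-1-benzoxepine-6-carbaldehyde | O=C[C@H]2[C@]3(C)CCC(=O)C(C)(C)O[C@H]3CC[C@]2(C)O[Si](CC)(CC)CC | intermediate
36 | (E)-alkene: (3S,5aS,6S,7R,9aS)-3,7-bis(triethylsilyloxy) unit A joined at C6 by CH=CH to C6 of (5aS,6S,7S,9aS)-3-oxo-7-(triethylsilyloxy) unit B | CC[Si](CC)(CC)O[C@H]1CC[C@]2(C)[C@H](CC[C@@](C)(O[Si](CC)(CC)CC)[C@H]2/C=C/[C@H]2[C@]3(C)CCC(=O)C(C)(C)O[C@H]3CC[C@]2(C)O[Si](CC)(CC)CC)OC1(C)C | intermediate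
37 | alkene triol ketone: as 36 with the three silyl ethers replaced by hydroxyl | O[C@H]1CC[C@]2(C)[C@H](CC[C@@](C)(O)[C@H]2/C=C/[C@H]2[C@]3(C)CCC(=O)C(C)(C)O[C@H]3CC[C@]2(C)O)OC1(C)C | intermediate
38 | alkene triacetate ketone: as 37 with the three hydroxyls acetylated | CC(=O)O[C@H]1CC[C@]2(C)[C@H](CC[C@@](C)(OC(C)=O)[C@H]2/C=C/[C@H]2[C@]3(C)CCC(=O)C(C)(C)O[C@H]3CC[C@]2(C)OC(C)=O)OC1(C)C | intermediate
39 | saturated triacetate ketone: as 38 with a CH2–CH2 bridge | CC(=O)O[C@H]1CC[C@]2(C)[C@H](CC[C@@](C)(OC(C)=O)[C@H]2CC[C@H]2[C@]3(C)CCC(=O)C(C)(C)O[C@H]3CC[C@]2(C)OC(C)=O)OC1(C)C | intermediate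
40 | CNP0169816.1: unit A (3S,5aS,6S,7R,9aS)-3,7-diacetoxy-2,2,5a,7-tetramethyldecahydro-1-benzoxepin-6-yl joined through CH2–CH2 to unit B (3S,5aS,6S,7S,9aS)-7-acetoxy-3-hydroxy-2,2,5a,7-tetramethyldecahydro-1-benzoxepin-6-yl | CC(=O)O[C@H]1CC[C@]2(C)[C@H](CC[C@@](C)(OC(C)=O)[C@H]2CC[C@H]2[C@]3(C)CC[C@H](O)C(C)(C)O[C@H]3CC[C@]2(C)OC(C)=O)OC1(C)C | target

## Step count and least certain steps

Total step count: 26. Longest linear sequence: 16 steps (3, 4, 5, 9 to 16, 22 to 26).

**Step 12 (bears the label "Proposed new method:").**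
- What may go wrong: the cyclobutane bond fails to ionise, because in the fused five-four system its overlap with the carbonyl π* orbital and with the ether lone pair is only partial. Alternatively the oxocarbenium ion is captured by a neighbouring silyl ether oxygen (bridged ketal formation) faster than by the silane.
- Fallback (known chemistry): reductive cleavage of the cyclobutyl ketone with SmI2 (HMPA, t-BuOH, THF, −78 °C). The ketyl radical opens the same C1–C5 bond towards the tertiary α-alkoxy radical; further reduction and protonation from the face anti to the angular methyl lead directly from 21 to ketone 23, which is carried on to 24 with the pyridinium salt in methanol as in step 12. This fallback makes no compound outside the list (F0).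

**Step 20 (bears the label "Proposed new method:").**
- What may go wrong: the same two processes as in step 12.
- Fallback: the same SmI2 cleavage, from 31 to ketone 33 and then to 34 (F0).

**Step 11 (key step).**
- What may go wrong: poor alkene-face selection. The two rotamers about the bond from the allylic stereocentre to the alkene differ little in strain, and in the desired chair the incoming methyl faces the axial triethylsilyloxy group. Crossed closure and slow six-ring formation are lesser risks.
- Fallback: the two oxygens are tied into a ring so that the tether loses two rotors and the axial oxygen no longer carries a freely rotating silyl group.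
  - From 19, buffered HF·pyridine removes the primary silyl group to give the diol 5-[(3R,4R)-3-hydroxy-4-(hydroxymethyl)-3,5-dimethylhex-5-en-1-yl]-2,2-dimethylfuran-3(2H)-one F1.
  - (t-Bu)2Si(OTf)2 and 2,6-lutidine give the cyclic di-tert-butylsilylene F2.
  - Irradiation as in step 11 gives the silylene-bridged photoadduct F3.
  - HF·pyridine gives the photoadduct diol F4.
  - Et3SiOTf (excess) and 2,6-lutidine return to the route at 21.

**Step 9 (step 17 carries the same uncertainty).**
- What may go wrong: low enantioface selection, because methyl and the CH2CH2 chain differ little in size, and slow addition of the β,γ-disubstituted boronate, which lets an uncatalysed racemic pathway compete.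
- Fallback: stereocontrol by the ring transition state only, followed by resolution. From 5 and 12 without the chiral diol (2,2′-biphenol as achiral exchange catalyst, 20 to 40 °C) the anti adduct forms as the racemate, that is 19 together with its enantiomer 5-[(3S,4S)-3-hydroxy-3,5-dimethyl-4-{[(triethylsilyl)oxy]methyl}hex-5-en-1-yl]-2,2-dimethylfuran-3(2H)-one F5. The two are separated by preparative chromatography on a chiral stationary phase, and the route is rejoined at 19.

**Step 15 (step 26 is the same reaction at the end of the route).**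
- What may go wrong: insufficient face selectivity if the intrinsic preference of the seven-membered ketone opposes the catalyst.
- Fallback: enzymatic reduction of 26 with a ketoreductase selected for the (3S)-alcohol (NADPH recycling with glucose dehydrogenase, aqueous buffer with 2-propanol as cosolvent). It gives 27 directly and makes no compound outside the list (F0).

**Step 22.**
- What may go wrong: slow addition between two neopentyl-type carbons, which gives time for proton transfer from the ring ketone or the aldehyde α-position to the sulfonyl carbanion, and for attack on the ketone.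
- Fallback: the ketone of unit B is removed before the coupling and its oxygen is marked with a benzyl group.
  - Ketone 33 is isolated after the triethylamine–methanol quench of step 20 and reduced as in step 15 to the (3S)-alcohol F6.
  - NaH and benzyl bromide give the benzyl ether F7.
  - Swern oxidation, which cleaves and oxidises the primary triethylsilyl ether directly, gives the aldehyde F8.
  - Olefination with 28 as in step 22 gives the alkene F9.
  - HF·pyridine gives the triol F10.
  - Acetylation as in step 24 gives the triacetate benzyl ether F11.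
  - H2 over Pd(OH)2/C saturates the bridge, removes the benzyl group and returns to the route at 40.

## Further compounds

F0 | step 12 | none | none
F0 | step 20 | none | none
F1 | step 11 | 5-[(3R,4R)-3-hydroxy-4-(hydroxymethyl)-3,5-dimethylhex-5-en-1-yl]-2,2-dimethylfuran-3(2H)-one | CC1(C)OC(CC[C@@](C)(O)[C@@H](CO)C(C)=C)=CC1=O
F2 | step 11 | 5-{2-[(4R,5R)-2,2-di-tert-butyl-4-methyl-5-(prop-1-en-2-yl)-1,3,2-dioxasilinan-4-yl]ethyl}-2,2-dimethylfuran-3(2H)-one | CC1(C)OC(CC[C@@](C)(O[Si]2(C(C)(C)C)C(C)(C)C)[C@@H](CO2)C(C)=C)=CC1=O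
F3 | step 11 | silylene-bridged photoadduct (9-O and 8-CH2O of 21 joined by di-tert-butylsilylene) | CC1(C)O[C@@]23CC[C@@](C)(O[Si]4(C(C)(C)C)C(C)(C)C)[C@@H](CO4)[C@]2(C)C[C@H]3C1=O
F4 | step 11 | (1R,5R,7S,8R,9R)-9-hydroxy-8-(hydroxymethyl)-3,3,7,9-tetramethyl-2-oxatricyclo[5.4.0.0(1,5)]undecan-4-one | CC1(C)O[C@@]23CC[C@@](C)(O)[C@@H](CO)[C@]2(C)C[C@H]3C1=O
F5 | step 9 | 5-[(3S,4S)-3-hydroxy-3,5-dimethyl-4-{[(triethylsilyl)oxy]methyl}hex-5-en-1-yl]-2,2-dimethylfuran-3(2H)-one | CC1(C)OC(CC[C@](C)(O)[C@H](CO[Si](CC)(CC)CC)C(C)=C)=CC1=O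
F0 | step 15 | none | none
F6 | step 22 | (3S,5aS,6R,7S,9aS)-2,2,5a,7-tetramethyl-7-[(triethylsilyl)oxy]-6-{[(triethylsilyl)oxy]methyl}decahydro-1-benzoxepin-3-ol | CC[Si](CC)(CC)OC[C@H]2[C@]3(C)CC[C@H](O)C(C)(C)O[C@H]3CC[C@]2(C)O[Si](CC)(CC)CC
F7 | step 22 | (3S,5aS,6R,7S,9aS)-3-(benzyloxy)-2,2,5a,7-tetramethyl-7-[(triethylsilyl)oxy]-6-{[(triethylsilyl)oxy]methyl}decahydro-1-benzoxepine | CC[Si](CC)(CC)OC[C@H]2[C@]3(C)CC[C@H](OCc4ccccc4)C(C)(C)O[C@H]3CC[C@]2(C)O[Si](CC)(CC)CC
F8 | step 22 | (3S,5aS,6S,7S,9aS)-3-(benzyloxy)-2,2,5a,7-tetramethyl-7-[(triethylsilyl)oxy]decahydro-1-benzoxepine-6-carbaldehyde | O=C[C@H]2[C@]3(C)CC[C@H](OCc4ccccc4)C(C)(C)O[C@H]3CC[C@]2(C)O[Si](CC)(CC)CC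
F9 | step 22 | (E)-alkene as 36 with a (3S)-benzyloxy group in place of the ketone of unit B | CC[Si](CC)(CC)O[C@H]1CC[C@]2(C)[C@H](CC[C@@](C)(O[Si](CC)(CC)CC)[C@H]2/C=C/[C@H]2[C@]3(C)CC[C@H](OCc4ccccc4)C(C)(C)O[C@H]3CC[C@]2(C)O[Si](CC)(CC)CC)OC1(C)C
F10 | step 22 | alkene triol benzyl ether (F9 without its three silyl groups) | O[C@H]1CC[C@]2(C)[C@H](CC[C@@](C)(O)[C@H]2/C=C/[C@H]2[C@]3(C)CC[C@H](OCc4ccccc4)C(C)(C)O[C@H]3CC[C@]2(C)O)OC1(C)C
F11 | step 22 | alkene triacetate benzyl ether | CC(=O)O[C@H]1CC[C@]2(C)[C@H](CC[C@@](C)(OC(C)=O)[C@H]2/C=C/[C@H]2[C@]3(C)CC[C@H](OCc4ccccc4)C(C)(C)O[C@H]3CC[C@]2(C)OC(C)=O)OC1(C)C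
A1 | alternative 1 | (3S,5aS,6S,7R,9aS)-6-ethenyl-7-hydroxy-2,2,5a,7-tetramethyldecahydro-1-benzoxepin-3-yl acetate | CC(=O)O[C@H]1CC[C@]2(C)[C@H](CC[C@@](C)(O)[C@H]2C=C)OC1(C)C
A2 | alternative 1 | 2,2,6-trimethyl-7-(3-oxobutyl)-6-[(1E)-3-(trimethylsilyl)prop-1-en-1-yl]oxepan-3-yl acetate (stereochemistry as in A1) | CC(=O)O[C@H]1CC[C@@](C)(/C=C/C[Si](C)(C)C)[C@H](CCC(C)=O)OC1(C)C
A3 | alternative 2 | hydroxy cyclopropane ketal: 2-hydroxy-1-(4-methylpent-3-en-1-yl)bicyclo[4.1.0]heptan-5-one ethylene ketal, cyclopropane syn to hydroxyl | CC(C)=CCC[C@@]12C[C@@H]1C3(CC[C@@H]2O)OCCO3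
A4 | alternative 2 | (8S)-7-(4-methylpent-3-en-1-yl)-1,4-dioxaspiro[4.5]dec-6-en-8-ol | CC(C)=CCCC1=CC2(CC[C@@H]1O)OCCO2
A5 | alternative 3 | bicyclic 2-methyl-tetrahydrooxepine: 6-[(benzyloxy)methyl]-2,5a,7-trimethyl-7-[(triethylsilyl)oxy]-4,5,5a,6,7,8,9,9a-octahydro-1-benzoxepine | CC1=CCC[C@]2(C)[C@H](CC[C@@](C)(O[Si](CC)(CC)CC)[C@H]2COCc3ccccc3)O1
A6 | alternative 3 | 3-[(benzyloxy)methyl]-2-(but-3-en-1-yl)-2,4-dimethyl-4-[(triethylsilyl)oxy]cyclohexyl acetate (stereochemistry as in A5) | C=CCC[C@]1(C)[C@H](CC[C@@](C)(O[Si](CC)(CC)CC)[C@H]1COCc2ccccc2)OC(C)=O
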